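**Retrosynthetic overview**

1. The strategy rests on the Z-trisubstituted C1=C10 alkene (CH3 on C10) of the ten-membered carbocycle C1–C10, which lies next to the C2 carbinol and is trans-fused at C6/C7 to the α-methylene γ-lactone. This alkene is made last, by ring-closing metathesis of the C2 vinyl group with the C10 methylene of diene 33.
2. 33 comes from the C8 carbinol 23 and the epoxy acid 31 (from crotonaldehyde, Sharpless epoxidation) by Mitsunobu esterification with inversion at C8, then desilylation.
3. 23 comes from a zinc Barbier union of bromomethyl butenolide 19 with 3-methylbut-3-enal 21. The chair transition state sets C7 trans to C6 but gives the 7,8-anti (8S) carbinol, the C8 epimer of the target; this is why the ester is attached with inversion.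
4. 19 comes from propargylic alcohol 14 (hydroalumination–iodination, carbonylative lactonisation), itself from enal 11 and alkyne 12. 11 comes from (S)-epichlorohydrin (C1–C3, C2 stereocentre) by carboalumination (E-C4=C5).
5. Ring order: lactone ring (step 9, exocyclic methylene in step 13), oxirane of the side chain (step 18), ten-membered ring (step 22).

Key step: step 22

Numbering: germacranolide numbering is used (ring C1–C10; lactone O on C6, C12 carbonyl, C11=C13 methylene on C7; ester oxygen on C8).

Assumption: in step 7 (S,S)-ProPhenol is taken as the ligand antipode that adds the alkynylzinc to the Si face of enal 11 (6R). The sense is to be confirmed on 14 by Mosher ester analysis, and (R,R)-ProPhenol is used if it proves opposite.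

**Route**

Step 1
Reactants: 1 (S)-epichlorohydrin; 2 ethynyltrimethylsilane
Product: 4 (S)-1-chloro-5-(trimethylsilyl)pent-4-yn-2-ol, via lithium (trimethylsilyl)acetylide 3 (not isolated)
Conditions: n-BuLi, THF, −78 °C; then BF3·OEt2, 1, −78 °C
Reagents that add atoms: none
Why: BF3-promoted opening of the epoxide at its CH2 carbon by the lithium acetylide (Yamaguchi–Hirao alkynylation) breaks no bond at the stereocentre, so the future C2 carbinol is taken from the chiral pool.

Step 2
Reactants: 4 (S)-1-chloro-5-(trimethylsilyl)pent-4-yn-2-ol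
Product: 5 (S)-2-(prop-2-yn-1-yl)oxirane
Conditions: K2CO3, MeOH, 0 °C to rt; volatile product kept as a concentrated ether solution
Reagents that add atoms: none
Why: Carbonate in methanol closes the chlorohydrin to the terminal epoxide (intramolecular Williamson etherification, stereocentre untouched) and cleaves the alkynyl C–Si bond in the same operation.

Step 3
Reactants: 5 (S)-2-(prop-2-yn-1-yl)oxirane
Product: 6 (S)-hex-1-en-5-yn-3-ol
Conditions: Me3S+ I− (3 equiv), n-BuLi (3 equiv), THF, −10 °C; then 5, −10 °C to rt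
Reagents that add atoms: trimethylsulfonium iodide, C[S+](C)C.[I-] (its ylide supplies the terminal CH2)
Why: Dimethylsulfonium methylide opens the epoxide at CH2 and the β-alkoxy sulfonium salt loses dimethyl sulfide (one-carbon homologation of a terminal epoxide to an allylic alcohol), which gives the C1 vinyl group without touching the C2 stereocentre.

Step 4
Reactants: 6 (S)-hex-1-en-5-yn-3-ol
Product: 7 (S)-tert-butyl(hex-1-en-5-yn-3-yloxy)dimethylsilane
Conditions: TBSCl, imidazole, DMF, rt
Reagents that add atoms: tert-butyldimethylsilyl chloride, CC(C)(C)[Si](C)(C)Cl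
Why: Standard silylation of a secondary alcohol gives an ether that should survive the organoaluminium, organozinc, hydride and palladium steps ahead.

Step 5
Reactants: 7 (S)-tert-butyl(hex-1-en-5-yn-3-yloxy)dimethylsilane
Product: 10 (2E,5S)-5-[(tert-butyldimethylsilyl)oxy]-3-methylhepta-2,6-dien-1-ol, via alkenyldimethylalane 8 (not isolated), via lithium butyl(alkenyl)dimethylalanate 9 (not isolated)
Conditions: Me3Al, Cp2ZrCl2 (25 mol %), CH2Cl2, 0 °C to rt; then n-BuLi, THF–hexane, −78 °C; (CH2O)n, −78 °C to rt
Reagents that add atoms: trimethylaluminium, C[Al](C)C; paraformaldehyde (as formaldehyde), C=O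
Why: Zirconium-catalysed syn methylalumination of the terminal alkyne (Negishi carboalumination) and hydroxymethylation of the alanate with retention fix the E-C4=C5 geometry, the monosubstituted alkene being much less reactive under these conditions.

Step 6
Reactants: 10 (2E,5S)-5-[(tert-butyldimethylsilyl)oxy]-3-methylhepta-2,6-dien-1-ol
Product: 11 (2E,5S)-5-[(tert-butyldimethylsilyl)oxy]-3-methylhepta-2,6-dienal
Conditions: MnO2, CH2Cl2, rt
Reagents that add atoms: none
Why: MnO2 oxidises only the allylic alcohol and should leave the alkene geometry, the silyl ether and the vinyl group unchanged.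

Step 7
Reactants: 11 (2E,5S)-5-[(tert-butyldimethylsilyl)oxy]-3-methylhepta-2,6-dienal; 12 tert-butyldimethyl(prop-2-yn-1-yloxy)silane
Product: 14 (4R,5E,8S)-1,8-bis[(tert-butyldimethylsilyl)oxy]-6-methyldeca-5,9-dien-2-yn-4-ol, via methyl(alkynyl)zinc 13 (not isolated)
Conditions: Me2Zn, (S,S)-ProPhenol (20 mol %), Ph3P=O (40 mol %), toluene, 0–4 °C
Reagents that add atoms: none
Why: Catalytic asymmetric alkynylation of an enal by an alkynylzinc on a dinuclear zinc–ProPhenol catalyst sets C6 (R) by reagent control, the remote C2 centre being too far away to interfere.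

Step 8
Reactants: 14 (4R,5E,8S)-1,8-bis[(tert-butyldimethylsilyl)oxy]-6-methyldeca-5,9-dien-2-yn-4-ol
Product: 16 (2Z,4R,5E,8S)-1,8-bis[(tert-butyldimethylsilyl)oxy]-2-iodo-6-methyldeca-2,5,9-trien-4-ol, via cyclic sodium alkenylalanate 15 (not isolated)
Conditions: NaAlH2(OCH2CH2OCH3)2, THF, −78 to 0 °C; then EtOAc; I2, THF, −78 °C
Reagents that add atoms: iodine, II
Why: Alkoxide-directed trans-hydroalumination of the propargylic alcohol puts hydride on C7 and aluminium on C11, and iodinolysis with retention gives the Z-iodoalkene with iodine cis to C6; the low temperature should keep the silyloxy group from leaving to an allene.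

Step 9
Reactants: 16 (2Z,4R,5E,8S)-1,8-bis[(tert-butyldimethylsilyl)oxy]-2-iodo-6-methyldeca-2,5,9-trien-4-ol
Product: 17 (5R)-3-{[(tert-butyldimethylsilyl)oxy]methyl}-5-[(1E,4S)-4-[(tert-butyldimethylsilyl)oxy]-2-methylhexa-1,5-dien-1-yl]furan-2(5H)-one
Conditions: PdCl2(PPh3)2 (5 mol %), CO (1 atm), K2CO3, THF, rt
Reagents that add atoms: carbon monoxide, [C-]#[O+]
Why: Palladium-catalysed carbonylative lactonisation (oxidative addition into C–I, CO insertion, capture of the acyl by the cis C6 hydroxyl) closes the butenolide ring with C13 already in place, and the mild heterogeneous base limits deprotonation at C6.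

Step 10
Reactants: 17 (5R)-3-{[(tert-butyldimethylsilyl)oxy]methyl}-5-[(1E,4S)-4-[(tert-butyldimethylsilyl)oxy]-2-methylhexa-1,5-dien-1-yl]furan-2(5H)-one
Product: 18 (5R)-5-[(1E,4S)-4-[(tert-butyldimethylsilyl)oxy]-2-methylhexa-1,5-dien-1-yl]-3-(hydroxymethyl)furan-2(5H)-one
Conditions: CSA (10 mol %), MeOH–CH2Cl2 1:1, 0 °C
Reagents that add atoms: none
Why: Acid-catalysed methanolysis cleaves the unhindered primary silyl ether much faster than the secondary C2 silyl ether, so the C13 hydroxyl should be freed selectively.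

Step 11
Reactants: 18 (5R)-5-[(1E,4S)-4-[(tert-butyldimethylsilyl)oxy]-2-methylhexa-1,5-dien-1-yl]-3-(hydroxymethyl)furan-2(5H)-one
Product: 19 (5R)-3-(bromomethyl)-5-[(1E,4S)-4-[(tert-butyldimethylsilyl)oxy]-2-methylhexa-1,5-dien-1-yl]furan-2(5H)-one
Conditions: CBr4, PPh3, CH2Cl2, 0 °C
Reagents that add atoms: carbon tetrabromide, BrC(Br)(Br)Br
Why: The Appel reaction turns the primary allylic alcohol into the bromide under neutral conditions, which avoids base-induced epimerisation of the acidic C6 position.

Step 12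
Reactants: 20 3-methylbut-3-en-1-ol
Product: 21 3-methylbut-3-enal
Conditions: Dess–Martin periodinane, NaHCO3, CH2Cl2, 0 °C; cold filtered solution used at once
Reagents that add atoms: none
Why: Buffered Dess–Martin oxidation gives the β,γ-unsaturated aldehyde, and immediate use without concentration or chromatography should prevent its conjugation to 3-methylbut-2-enal.

Step 13
Reactants: 19 (5R)-3-(bromomethyl)-5-[(1E,4S)-4-[(tert-butyldimethylsilyl)oxy]-2-methylhexa-1,5-dien-1-yl]furan-2(5H)-one; 21 3-methylbut-3-enal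
Product: 23 (4R,5R)-5-[(1E,4S)-4-[(tert-butyldimethylsilyl)oxy]-2-methylhexa-1,5-dien-1-yl]-4-[(1S)-1-hydroxy-3-methylbut-3-en-1-yl]-3-methylideneoxolan-2-one, via allylzinc bromide 22 (not isolated)
Conditions: Zn dust, THF–sat. aq. NH4Cl, 0 °C to rt
Reagents that add atoms: none
Why: In this zinc Barbier allylation the allylzinc reacts at its γ-carbon C7 on the face anti to the C6 substituent (C7 R, trans-lactone) through a chair Zimmerman–Traxler transition state in which the ring-locked E-type allyl unit leads to the 7,8-anti carbinol (C8 S), the epimer that step 20 inverts.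

Step 14
Reactants: 24 (E)-but-2-enal
Product: 25 (Z)-2-iodobut-2-enal
Conditions: I2, K2CO3, DMAP (20 mol %), THF–H2O 1:1, rt
Reagents that add atoms: iodine, II
Why: Amine-catalysed α-iodination of an enal (conjugate addition of DMAP, iodination of the enolate, elimination) leaves the formyl group trans to the methyl group, so iodine ends cis to CH3.

Step 15
Reactants: 25 (Z)-2-iodobut-2-enal
Product: 26 (Z)-2-iodobut-2-en-1-ol
Conditions: NaBH4, CeCl3·7H2O, MeOH, 0 °C
Reagents that add atoms: none
Why: Luche reduction gives clean 1,2-reduction of the enal without loss of iodine or alkene geometry.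

Step 16
Reactants: 26 (Z)-2-iodobut-2-en-1-ol
Product: 27 (Z)-tert-butyl[(2-iodobut-2-en-1-yl)oxy]dimethylsilane
Conditions: TBSCl, imidazole, DMF, rt
Reagents that add atoms: tert-butyldimethylsilyl chloride, CC(C)(C)[Si](C)(C)Cl
Why: Silylation marks this CH2O arm (trans to CH3) as the future hydroxymethyl group of the side chain.

Step 17
Reactants: 27 (Z)-tert-butyl[(2-iodobut-2-en-1-yl)oxy]dimethylsilane
Product: 29 (E)-2-{[(tert-butyldimethylsilyl)oxy]methyl}but-2-en-1-ol, via alkenyllithium 28 (not isolated)
Conditions: t-BuLi (2.1 equiv), Et2O, −78 °C; then (CH2O)n, −78 °C to rt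
Reagents that add atoms: paraformaldehyde (as formaldehyde), C=O
Why: Lithium–iodine exchange and hydroxymethylation both proceed with retention at the alkenyl carbon, so the free CH2OH is placed cis to the methyl group.

Step 18
Reactants: 29 (E)-2-{[(tert-butyldimethylsilyl)oxy]methyl}but-2-en-1-ol
Product: 30 [(2R,3R)-2-{[(tert-butyldimethylsilyl)oxy]methyl}-3-methyloxiran-2-yl]methanol
Conditions: Ti(OiPr)4 (10 mol %), L-(+)-diethyl tartrate (12 mol %), t-BuOOH, 4 Å MS, CH2Cl2, −20 °C
Reagents that add atoms: tert-butyl hydroperoxide, CC(C)(C)OO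
Why: In the Sharpless asymmetric epoxidation the titanium–tartrate complex binds the free allylic hydroxyl and, with the L-(+)-tartrate, delivers oxygen to the alkene face that gives the 2R,3R epoxide (reagent control), with methyl and CH2OH cis as in the alkene.

Step 19
Reactants: 30 [(2R,3R)-2-{[(tert-butyldimethylsilyl)oxy]methyl}-3-methyloxiran-2-yl]methanol
Product: 31 (2R,3R)-2-{[(tert-butyldimethylsilyl)oxy]methyl}-3-methyloxirane-2-carboxylic acid
Conditions: TEMPO (20 mol %), PhI(OAc)2 (2.2 equiv), MeCN–H2O 1:1, rt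
Reagents that add atoms: water, O
Why: Oxoammonium oxidation of the primary alcohol through the aldehyde hydrate gives the acid under near-neutral conditions that the epoxide and the silyl ether should tolerate.

Step 20
Reactants: 23 (4R,5R)-5-[(1E,4S)-4-[(tert-butyldimethylsilyl)oxy]-2-methylhexa-1,5-dien-1-yl]-4-[(1S)-1-hydroxy-3-methylbut-3-en-1-yl]-3-methylideneoxolan-2-one; 31 (2R,3R)-2-{[(tert-butyldimethylsilyl)oxy]methyl}-3-methyloxirane-2-carboxylic acid
Product: 32 (1R)-1-[(2R,3R)-2-[(1E,4S)-4-[(tert-butyldimethylsilyl)oxy]-2-methylhexa-1,5-dien-1-yl]-4-methylidene-5-oxooxolan-3-yl]-3-methylbut-3-en-1-yl (2R,3R)-2-{[(tert-butyldimethylsilyl)oxy]methyl}-3-methyloxirane-2-carboxylate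
Conditions: PPh3, DIAD, toluene, 0 °C to rt
Reagents that add atoms: none
Why: In the Mitsunobu esterification the C8 hydroxyl is activated as an alkoxyphosphonium ion and displaced by the carboxylate in an SN2 step, which inverts C8 from S to R and installs the side chain in one operation.

Step 21
Reactants: 32 (the bis-silyl ether from step 20)
Product: 33 (1R)-1-[(2R,3R)-2-[(1E,4S)-4-hydroxy-2-methylhexa-1,5-dien-1-yl]-4-methylidene-5-oxooxolan-3-yl]-3-methylbut-3-en-1-yl (2R,3R)-2-(hydroxymethyl)-3-methyloxirane-2-carboxylate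
Conditions: HF·pyridine, pyridine, THF, 0 °C to rt
Reagents that add atoms: none
Why: Buffered fluoride cleaves both silyl ethers and should leave the epoxy ester, the α-methylene lactone and the alkenes untouched, which frees the allylic C2 hydroxyl for the ring closure.

Step 22
Reactants: 33 (the diene diol from step 21)
Product: 34 target, (3aR,4R,6Z,8S,10E,11aR)-8-hydroxy-6,10-dimethyl-3-methylidene-2-oxo-2,3,3a,4,5,8,9,11a-octahydrocyclodeca[b]furan-4-yl (2R,3R)-2-(hydroxymethyl)-3-methyloxirane-2-carboxylate
Conditions: second-generation Grubbs catalyst RuCl2(=CHPh)(H2IMes)(PCy3) (15 mol %), 1,4-benzoquinone (20 mol %), toluene (1 mM), 80 °C, argon sparge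
Reagents that add atoms: none
Why: By the Chauvin mechanism the catalyst benzylidene exchanges with the only monosubstituted alkene, the C1 vinyl group, and the ruthenium alkylidene at C1 adds to the 1,1-disubstituted C10 methylene to give a ruthenacyclobutane whose cycloreversion forms C1=C10 and expels ethene. The closest known reaction type is ring-closing metathesis to medium rings that contain a cis trisubstituted alkene. The ten-membered carbocycle is closed end to end by alkene–alkene metathesis, with the trans-fused lactone and the E-C4=C5 alkene acting as two rigid turns that hold C1 and C10 near each other. No stereocentre is formed; the Z geometry is the one expected from closure of a ten-membered ring, where the ruthenacycle leading to the cis alkene is the less strained, and it is to be checked by NOE. Site selectivity among the five alkenes should hold because the C11=C13 methylene is electron-poor and hindered and could close only to an eight-membered ring holding a trans alkene, the trisubstituted C4=C5 alkene is unreactive, and two 1,1-disubstituted alkenes do not combine with this catalyst. The free allylic C2 hydroxyl is expected to speed the closure, high dilution to suppress cross-metathesis, and benzoquinone to suppress isomerisation of the allylic alcohol to a ketone.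

**Compound list**

1 | (S)-epichlorohydrin | ClC[C@@H]1CO1 | starting material
2 | ethynyltrimethylsilane | C#C[Si](C)(C)C | starting material
3 | lithium (trimethylsilyl)acetylide | [Li]C#C[Si](C)(C)C | intermediate (not isolated)
4 | (S)-1-chloro-5-(trimethylsilyl)pent-4-yn-2-ol | C[Si](C)(C)C#CC[C@H](O)CCl | intermediate
5 | (S)-2-(prop-2-yn-1-yl)oxirane | C#CC[C@H]1CO1 | intermediate
6 | (S)-hex-1-en-5-yn-3-ol | C#CC[C@H](O)C=C | intermediate
7 | (S)-tert-butyl(hex-1-en-5-yn-3-yloxy)dimethylsilane | C#CC[C@H](O[Si](C)(C)C(C)(C)C)C=C | intermediate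
8 | (E)-alkenyldimethylalane from 7 | C[Al](C)/C=C(\C)C[C@H](O[Si](C)(C)C(C)(C)C)C=C | intermediate (not isolated)
9 | lithium butyl(alkenyl)dimethylalanate | [Li+].CCCC[Al-](C)(C)/C=C(\C)C[C@H](O[Si](C)(C)C(C)(C)C)C=C | intermediate (not isolated)
10 | (2E,5S)-5-[(tert-butyldimethylsilyl)oxy]-3-methylhepta-2,6-dien-1-ol | OC/C=C(\C)C[C@H](O[Si](C)(C)C(C)(C)C)C=C | intermediate
11 | (2E,5S)-5-[(tert-butyldimethylsilyl)oxy]-3-methylhepta-2,6-dienal | O=C/C=C(\C)C[C@H](O[Si](C)(C)C(C)(C)C)C=C | intermediate
12 | tert-butyldimethyl(prop-2-yn-1-yloxy)silane | C#CCO[Si](C)(C)C(C)(C)C | starting material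
13 | methyl[3-(tert-butyldimethylsilyloxy)prop-1-ynyl]zinc | C[Zn]C#CCO[Si](C)(C)C(C)(C)C | intermediate (not isolated)
14 | (4R,5E,8S)-1,8-bis[(tert-butyldimethylsilyl)oxy]-6-methyldeca-5,9-dien-2-yn-4-ol | CC(C)(C)[Si](C)(C)OCC#C[C@H](O)/C=C(\C)C[C@H](O[Si](C)(C)C(C)(C)C)C=C | intermediate
15 | cyclic sodium alkenylalanate (Al on C11 and on the C6 oxygen) | [Na+].COCCO[Al-]1(OCCOC)O[C@H](/C=C(\C)C[C@H](O[Si](C)(C)C(C)(C)C)C=C)C=C1CO[Si](C)(C)C(C)(C)C | intermediate (not isolated)
16 | (2Z,4R,5E,8S)-1,8-bis[(tert-butyldimethylsilyl)oxy]-2-iodo-6-methyldeca-2,5,9-trien-4-ol | CC(C)(C)[Si](C)(C)OC/C(I)=C/[C@H](O)/C=C(\C)C[C@H](O[Si](C)(C)C(C)(C)C)C=C | intermediate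
17 | (5R)-3-{[(tert-butyldimethylsilyl)oxy]methyl}-5-[(1E,4S)-4-[(tert-butyldimethylsilyl)oxy]-2-methylhexa-1,5-dien-1-yl]furan-2(5H)-one | CC(C)(C)[Si](C)(C)OCC1=C[C@@H](/C=C(\C)C[C@H](O[Si](C)(C)C(C)(C)C)C=C)OC1=O | intermediate
18 | (5R)-5-[(1E,4S)-4-[(tert-butyldimethylsilyl)oxy]-2-methylhexa-1,5-dien-1-yl]-3-(hydroxymethyl)furan-2(5H)-one | OCC1=C[C@@H](/C=C(\C)C[C@H](O[Si](C)(C)C(C)(C)C)C=C)OC1=O | intermediate
19 | (5R)-3-(bromomethyl)-5-[(1E,4S)-4-[(tert-butyldimethylsilyl)oxy]-2-methylhexa-1,5-dien-1-yl]furan-2(5H)-one | BrCC1=C[C@@H](/C=C(\C)C[C@H](O[Si](C)(C)C(C)(C)C)C=C)OC1=O | intermediate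
20 | 3-methylbut-3-en-1-ol | C=C(C)CCO | starting material
21 | 3-methylbut-3-enal | C=C(C)CC=O | intermediate
22 | allylzinc bromide from 19 | Br[Zn]CC1=C[C@@H](/C=C(\C)C[C@H](O[Si](C)(C)C(C)(C)C)C=C)OC1=O | intermediate (not isolated)
23 | (4R,5R)-5-[(1E,4S)-4-[(tert-butyldimethylsilyl)oxy]-2-methylhexa-1,5-dien-1-yl]-4-[(1S)-1-hydroxy-3-methylbut-3-en-1-yl]-3-methylideneoxolan-2-one (6R,7R,8S) | C=C(C)C[C@H](O)[C@H]1C(=C)C(=O)O[C@@H]1/C=C(\C)C[C@H](O[Si](C)(C)C(C)(C)C)C=C | intermediate
24 | (E)-but-2-enal | C/C=C/C=O | starting material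
25 | (Z)-2-iodobut-2-enal | C/C=C(\I)C=O | intermediate
26 | (Z)-2-iodobut-2-en-1-ol | C/C=C(\I)CO | intermediate
27 | (Z)-tert-butyl[(2-iodobut-2-en-1-yl)oxy]dimethylsilane | C/C=C(\I)CO[Si](C)(C)C(C)(C)C | intermediate
28 | alkenyllithium from 27 | C/C=C(\[Li])CO[Si](C)(C)C(C)(C)C | intermediate (not isolated)
29 | (E)-2-{[(tert-butyldimethylsilyl)oxy]methyl}but-2-en-1-ol | C/C=C(\CO)CO[Si](C)(C)C(C)(C)C | intermediate
30 | [(2R,3R)-2-{[(tert-butyldimethylsilyl)oxy]methyl}-3-methyloxiran-2-yl]methanol | OC[C@]1(CO[Si](C)(C)C(C)(C)C)O[C@@H]1C | intermediate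
31 | (2R,3R)-2-{[(tert-butyldimethylsilyl)oxy]methyl}-3-methyloxirane-2-carboxylic acid | OC(=O)[C@]1(CO[Si](C)(C)C(C)(C)C)O[C@@H]1C | intermediate
32 | bis-silyl ether of the ring-closing precursor (C8 R ester, C2 and side-chain O-TBS) | C=C(C)C[C@@H](OC(=O)[C@]2(CO[Si](C)(C)C(C)(C)C)O[C@@H]2C)[C@H]1C(=C)C(=O)O[C@@H]1/C=C(\C)C[C@H](O[Si](C)(C)C(C)(C)C)C=C | intermediate
33 | ring-closing precursor, trans-lactone diene with free C2 hydroxyl and C8 epoxy ester | C=C(C)C[C@@H](OC(=O)[C@]2(CO)O[C@@H]2C)[C@H]1C(=C)C(=O)O[C@@H]1/C=C(\C)C[C@H](O)C=C | intermediate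
34 | target germacranolide | C=C1C(=O)O[C@@H]2/C=C(\C)C[C@H](O)/C=C(/C)C[C@@H](OC(=O)[C@]3(CO)O[C@@H]3C)[C@@H]12 | target

**Step count and risks**

Total step count: 22. Longest linear sequence: 15 steps (steps 1–11, 13, 20, 21, 22).

Steps most likely to fail:

1. Step 22. The ruthenium alkylidene at C1 may be consumed by intermolecular metathesis (oligomers) faster than it closes the strained ring, or closure may give the E alkene. Fallback, from 23 back to 34: the ring is closed before the acylation, on a substrate with a small free 8-hydroxyl in place of the ester and a different conformation of the C7 arm. Carbinol 23 is treated with the same catalyst at high dilution to give the ten-membered 8S alcohol F1. F1 is esterified with acid 31 under Mitsunobu conditions with inversion to the macrocyclic bis-silyl ether F2. HF·pyridine then gives 34.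

2. Step 20. The alkoxyphosphonium ion at C8 may undergo elimination toward C7 or C9 (conjugated dienes), or the hindered carbinol may fail to react. Fallback, from 23 back to 32: inversion and acylation are separated. Tf2O and pyridine at −40 °C give the triflate F3. Tetrabutylammonium nitrite in DMF displaces it with inversion (Lattrell–Dax) to the nitrite ester F4, which is hydrolysed on work-up to the 8R alcohol F5. Acid 31 is converted with 2,4,6-trichlorobenzoyl chloride and Et3N to the mixed anhydride F6, which acylates F5 with DMAP in toluene (Yamaguchi esterification, retention) to give 32.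

3. Step 7. The facial selectivity of the alkynylzinc addition may be low or of the wrong sense, or methyl transfer from Me2Zn may compete. Fallback, from 11 and 12 back to 14: the stereocentre is set by reduction instead of addition. Alkyne 12 is lithiated with n-BuLi to the acetylide F7, which adds to 11 to give the C6-epimeric alcohols F8. MnO2 gives the ynone F9. Midland reduction with (R)-Alpine-Borane, in which the alkynyl group is the small substituent, should give the 6R alcohol 14.

**Further compounds**

F1 | step 22 | ten-membered 8S alcohol with C2 O-TBS | C=C1C(=O)O[C@@H]2/C=C(\C)C[C@H](O[Si](C)(C)C(C)(C)C)/C=C(/C)C[C@H](O)[C@@H]12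
F2 | step 22 | macrocyclic bis-silyl ether of the target | C=C1C(=O)O[C@@H]2/C=C(\C)C[C@H](O[Si](C)(C)C(C)(C)C)/C=C(/C)C[C@@H](OC(=O)[C@]3(CO[Si](C)(C)C(C)(C)C)O[C@@H]3C)[C@@H]12
F3 | step 20 | C8 (S) triflate of 23 | C=C(C)C[C@H](OS(=O)(=O)C(F)(F)F)[C@H]1C(=C)C(=O)O[C@@H]1/C=C(\C)C[C@H](O[Si](C)(C)C(C)(C)C)C=C
F4 | step 20 | C8 (R) nitrite ester | C=C(C)C[C@@H](ON=O)[C@H]1C(=C)C(=O)O[C@@H]1/C=C(\C)C[C@H](O[Si](C)(C)C(C)(C)C)C=C
F5 | step 20 | C8 (R) alcohol, the 8-epimer of 23 | C=C(C)C[C@@H](O)[C@H]1C(=C)C(=O)O[C@@H]1/C=C(\C)C[C@H](O[Si](C)(C)C(C)(C)C)C=C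
F6 | step 20 | mixed anhydride of 31 with 2,4,6-trichlorobenzoic acid | O=C(OC(=O)c1c(Cl)cc(Cl)cc1Cl)[C@]1(CO[Si](C)(C)C(C)(C)C)O[C@@H]1C
F7 | step 7 | lithium acetylide of 12 | [Li]C#CCO[Si](C)(C)C(C)(C)C
F8 | step 7 | C6-epimeric mixture of 14 | CC(C)(C)[Si](C)(C)OCC#CC(O)/C=C(\C)C[C@H](O[Si](C)(C)C(C)(C)C)C=C
F9 | step 7 | (5E,8S)-1,8-bis[(tert-butyldimethylsilyl)oxy]-6-methyldeca-5,9-dien-2-yn-4-one | CC(C)(C)[Si](C)(C)OCC#CC(=O)/C=C(\C)C[C@H](O[Si](C)(C)C(C)(C)C)C=C
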